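At the 4.00 min reading, the north-west flask holds 5.8% electrophile and 64.1% product; here is what to expect at 8.0 min.

all flasks: electrophile 0.10 M

| charge | nucleophile | free base | protic impurity | remark | time |
|---|---|---|---|---|---|
| north-west | 1 equiv | 1.5 equiv | 0.030 M | the very flask that is asked about, followed so far |  |
| north-east | 1 equiv | 1.5 equiv | 0.020 M | run made earlier |  |
| flask | 1.00 equiv | 1.50 equiv | 0.0300 M |  | 8.0 min |

| run | time / min | electrophile / % | product / % |
|---|---|---|---|
| north-west | 1.00 | 20.9 | 50.5 |
| north-west | 2.00 | 12.7 | 59.0 |
| north-west | 3.00 | 8.7 | 62.7 |
| north-west | 4.00 | 5.8 | 64.1 |
| north-east | 0.250 | 53.3 | 34.0 |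
| north-east | 0.667 | 33.3 | 50.2 |
| north-east | 1.33 | 23.8 | 56.5 |
| north-east | 3.00 | 13.4 | 66.3 |

(readings scatter by 0.5 percentage points)

- amounts and yields of product count idle adduct too
- the numbers in the tables scatter by 0.5 percentage points (one standard deviation)
- reactions considered so far: electrophile + nucleophile -> acid set free + product; nucleophile + acid set free <-> protonated nucleophile; acid set free + free base <-> salt of the base; electrophile + protic impurity -> quenched substrate; nucleophile + product <-> idle adduct; acid set free -> by-product carried off
- the earlier runs do not show how much of nucleophile is bound; that part of a forecast is a guess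

- part of the electrophile that has reacted at 8.0 min
- share of free nucleophile in free nucleophile and protonated nucleophile together, at 8.0 min

1. Reading the balance: electrophile missing from both columns is 30.1% in the north-west run and 20.3% in the north-east run, which match their impurity charges.

2. Call the reach the nucleophile equivalents plus the impurity equivalents, that is, what can consume electrophile: 1.30 equiv here. Since this exceeds one, the electrophile is the limiting reagent against its two partners together, and if the impurity takes its full charge, 0.0300 M of nucleophile stays over in its free, protonated and adduct forms.

3. My reckoning replaces the north-west curve by its mean decay from 2.00 min to 4.00 min, 0.392 /min, which, held on to 8.0 min, leaves 1.21% electrophile. The decay has slowed from 0.498 /min, so expect somewhat more.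

4. The electrophile left at the last north-west reading, 0.005800 M, is less than the spare nucleophile reckoned above.

5. The forecast gives 98.8% and 75%, adding “The fr value is softer”.

    electrophile + nucleophile → acid set free + product (k = 34.0 /M/min)
    nucleophile + acid set free ⇌ protonated nucleophile, settled at all times (K = 5100 /M)
    acid set free + free base ⇌ salt of the base, settled at all times (K = 590 /M)
    electrophile + protic impurity → quenched substrate (k = 57.0 /M/min)
    nucleophile + product ⇌ idle adduct, settled at all times (K = 11.0 /M)
    acid set free → by-product carried off (k = 0.0720 /min)

The flask gives 97.5% reacted and a free share of 21.5%. Its unused nucleophile, close to the spare 0.0300 M, stands as 0.0221 M protonated, 0.00604 M free and 0.004216 M in idle adduct. The half-life of acid set free by its carrying off alone, 9.6 min, is longer than the 8.0 min elapsed. By then 3.17 × 10⁻⁴ M has left as by-product, less than the protonated nucleophile. The neighbour flask with 0.250 equiv of nucleophile has a reach of 0.550 equiv, and 54.9% of its electrophile has reacted.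

The data come from a simulation for an exercise; the scatter is artificial.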